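**Retrosynthetic overview**
- The target is (4R,6S)-4,6-dihydroxy-4-[(10Z)-heptadec-10-enyl]cyclohex-2-enone. It has one ring (carbocycle C1–C6) and two stereocentres, and the hydroxyls on C4 and C6 are cis.
- Enabling feature: O–C4 and O–C6 stand cis-1,3 across C5 of the cyclohexenone ring. C4 is fully substituted (a tertiary cation site) and C2 lies α to the C1 carbonyl (an acyl thionium site). A carbonyl tether on O6 can therefore reach C4 through a temporary 2,4-dioxabicyclo[3.3.1]nonane.
- Disconnections: C2=C3 comes from a sulfoxide syn-elimination. The C2–C3 and C4–O bonds come from one Pummerer-triggered cation–olefin bicyclisation of an acyclic β-keto sulfoxide whose only carbon stereocentre is C6.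
- The acyclic precursor comes from methyl (S)-glycidate (C5, C6, C1), methyl phenyl sulfoxide (C2), 2,3-dibromopropene (C3, C4, C1′) and palmitoleyl alcohol (C2′–C17′ with the Z-alkene).
- Ring order: the carbocycle and the temporary cyclic carbonate close in the same operation, carbocycle first. The carbonate ring is hydrolysed in the last step.

Key step: step 6

Assumption: the configuration at sulfur in 12 and 16 and at the sulfur-bearing ring carbon in 14–16 has no consequence, so these centres are left undefined in names and SMILES.

**Step 1**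
Reactants: 1 (9Z)-hexadec-9-en-1-ol (palmitoleyl alcohol)
Product: 2 (9Z)-1-bromohexadec-9-ene
Conditions: CBr4, PPh3, CH2Cl2, 0 °C
Reagents that add atoms: carbon tetrabromide, BrC(Br)(Br)Br
Why: Appel reaction, in which bromide displaces the oxyphosphonium salt of the primary alcohol in an SN2 step under neutral conditions that leave the Z-alkene untouched.

**Step 2**
Reactants: 2 (9Z)-1-bromohexadec-9-ene; 3 2,3-dibromopropene
Product: 5 (12Z)-2-bromononadeca-1,12-diene, via Grignard reagent 4 (not isolated)
Conditions: Mg, Et2O, reflux; then 3, Et2O, 0 → 35 °C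
Reagents that add atoms: none
Why: Grignard formation followed by allylic substitution, in which only the allylic C–Br bond of 3 is displaced and the vinylic bromide survives, a long-established way to 2-bromo-1-alkenes.

**Step 3**
Reactants: 5 (12Z)-2-bromononadeca-1,12-diene; 6 methyl (2S)-oxirane-2-carboxylate (methyl (S)-glycidate)
Product: 8 methyl (2S,14Z)-2-hydroxy-4-methylidenehenicos-14-enoate, via alkenyl Grignard reagent 7 (not isolated)
Conditions: Mg, THF, 50 °C; CuI (10 mol %), −40 °C; then 6, −40 → −20 °C; aqueous work-up
Reagents that add atoms: none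
Why: Copper-catalysed epoxide opening by an alkenyl Grignard reagent, in which the soft alkenylcopper species attacks the unhindered CH2 of the glycidate faster than the ester and no bond to the stereocentre is touched, so the S centre (later C6 of the target) comes unchanged from 6.

**Step 4**
Reactants: 8 methyl (2S,14Z)-2-hydroxy-4-methylidenehenicos-14-enoate
Product: 9 methyl (2S,14Z)-2-[(dimethylcarbamoyl)oxy]-4-methylidenehenicos-14-enoate
Conditions: Me2NCOCl, DMAP (cat.), pyridine, 50 °C
Reagents that add atoms: dimethylcarbamoyl chloride, CN(C)C(=O)Cl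
Why: DMAP-catalysed O-carbamoylation (acyl transfer) of the secondary alcohol without change at the stereocentre, which installs a group that is inert to the carbanion of step 5 and later acts as the internal oxygen nucleophile.

**Step 5**
Reactants: 9 methyl (2S,14Z)-2-[(dimethylcarbamoyl)oxy]-4-methylidenehenicos-14-enoate; 10 methyl phenyl sulfoxide
Product: 12 (3S,15Z)-5-methylidene-2-oxo-1-(phenylsulfinyl)docos-15-en-3-yl dimethylcarbamate, via lithiated sulfoxide 11 (not isolated)
Conditions: 10 (2.2 equiv), LiN(iPr)2 (2.1 equiv), THF, −78 °C; then 9, −78 → −40 °C; AcOH quench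
Reagents that add atoms: none
Why: Claisen-type acylation of an α-sulfinyl carbanion by the methyl ester (the classical β-keto sulfoxide synthesis), in which the second equivalent of carbanion deprotonates the product at once between S and C=O, so that over-addition and enolisation towards the stereocentre are suppressed and the far less electrophilic carbamate is left alone.

**Step 6**
Reactants: 12 (3S,15Z)-5-methylidene-2-oxo-1-(phenylsulfinyl)docos-15-en-3-yl dimethylcarbamate
Product: 15 (1R,5S)-1-[(10Z)-heptadec-10-en-1-yl]-7-(phenylsulfanyl)-2,4-dioxabicyclo[3.3.1]nonane-3,6-dione, via acyl thionium triflate 13 (not isolated), via bicyclic iminium triflate 14 (not isolated)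
Conditions: Tf2O (1.05 equiv), 2,6-di-tert-butyl-4-methylpyridine (2.5 equiv), CH2Cl2 (0.01 M), −78 → −20 °C; then NaOAc/AcOH buffer (pH 5), THF–H2O, 23 °C
Reagents that add atoms: water, O
Why: Proposed new method: Tf2O turns the sulfoxide into a triflyloxysulfonium salt, the hindered pyridine removes the acidic proton between sulfur and carbonyl, and loss of triflate gives the α-acyl thionium ion 13 (Pummerer reaction), whose carbon is attacked by the CH2 terminus of the 1,1-disubstituted alkene while the carbamate carbonyl oxygen captures the tertiary cation that develops, giving iminium salt 14, which buffered water hydrolyses to the cyclic carbonate 15. The closest known reaction types are the Pummerer-initiated cation–olefin cyclisation of unsaturated β-keto sulfoxides to 2-(arylsulfanyl)cyclohexanones and the halocyclisation of homoallylic carbamates and tert-butyl carbonates to six-membered cyclic carbonates, and the new element is their merger, with a carbon electrophile in the place of the halonium ion. The carbocycle closes in the 6-endo-trig mode (the 5-exo mode would need a primary cation) and the temporary 1,3-dioxane ring in the 6-exo-trig mode. The new quaternary stereocentre is controlled by the S-configured carbinol carbon through the O–C–O tether, because a 2,4-dioxabicyclo[3.3.1]nonane can only exist with both C–O bonds on one face of the carbocycle, so that internal capture can give nothing but the cis-4,6 relation and thus the R centre, whereas the sulfur-bearing carbon is formed without control and is erased in step 7. The step needs the thionium ion to choose the near 1,1-disubstituted alkene over the remote Z-alkene (secured by proximity and by the higher nucleophilicity of the former), it needs freedom from vinyl sulfide formation (13 has no β-hydrogen), and it needs internal capture to be faster than proton loss (favoured by low temperature, the non-nucleophilic triflate counter-ion and a base too hindered to reach the cation).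

**Step 7**
Reactants: 15 (1R,5S)-1-[(10Z)-heptadec-10-en-1-yl]-7-(phenylsulfanyl)-2,4-dioxabicyclo[3.3.1]nonane-3,6-dione
Product: 17 (1R,5S)-1-[(10Z)-heptadec-10-en-1-yl]-2,4-dioxabicyclo[3.3.1]non-7-ene-3,6-dione, via keto sulfoxide 16 (not isolated)
Conditions: mCPBA (1.0 equiv), CH2Cl2, −78 °C; solvent change to toluene, 90 °C
Reagents that add atoms: none
Why: Chemoselective sulfide oxidation (sulfur reacts far faster than a dialkyl alkene with one equivalent of peracid at −78 °C) followed by thermal sulfoxide syn-elimination, which can only take a hydrogen from C8 and so places the double bond in conjugation, while both stereocentres are bridgeheads and cannot epimerise.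

**Step 8**
Reactants: 17 (1R,5S)-1-[(10Z)-heptadec-10-en-1-yl]-2,4-dioxabicyclo[3.3.1]non-7-ene-3,6-dione
Product: 18 (4R,6S)-4-[(10Z)-heptadec-10-en-1-yl]-4,6-dihydroxycyclohex-2-en-1-one (target)
Conditions: LiOH (2.2 equiv), THF–H2O, 0 °C, argon; neutralised with pH 7 phosphate buffer
Reagents that add atoms: none
Why: Saponification of the cyclic carbonate, in which hydroxide attacks only the carbonate carbonyl and the hydrogen carbonate monoester loses CO2, so both C–O bonds at the stereocentres stay intact (retention), and short, cold, oxygen-free treatment is chosen to avoid enolisation at C6.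

**Compound list**
1 | (9Z)-hexadec-9-en-1-ol | CCCCCC/C=C\CCCCCCCCO | starting material
2 | (9Z)-1-bromohexadec-9-ene | CCCCCC/C=C\CCCCCCCCBr | intermediate
3 | 2,3-dibromopropene | C=C(Br)CBr | starting material
4 | [(9Z)-hexadec-9-en-1-yl]magnesium bromide | CCCCCC/C=C\CCCCCCCC[Mg]Br | intermediate
5 | (12Z)-2-bromononadeca-1,12-diene | CCCCCC/C=C\CCCCCCCCCC(Br)=C | intermediate
6 | methyl (2S)-oxirane-2-carboxylate | COC(=O)[C@@H]1CO1 | starting material
7 | [(12Z)-nonadeca-1,12-dien-2-yl]magnesium bromide | CCCCCC/C=C\CCCCCCCCCC(=C)[Mg]Br | intermediate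
8 | methyl (2S,14Z)-2-hydroxy-4-methylidenehenicos-14-enoate | CCCCCC/C=C\CCCCCCCCCC(=C)C[C@H](O)C(=O)OC | intermediate
9 | methyl (2S,14Z)-2-[(dimethylcarbamoyl)oxy]-4-methylidenehenicos-14-enoate | CCCCCC/C=C\CCCCCCCCCC(=C)C[C@H](OC(=O)N(C)C)C(=O)OC | intermediate
10 | methyl phenyl sulfoxide | CS(=O)c1ccccc1 | starting material
11 | [(phenylsulfinyl)methyl]lithium | [Li]CS(=O)c1ccccc1 | intermediate
12 | (3S,15Z)-5-methylidene-2-oxo-1-(phenylsulfinyl)docos-15-en-3-yl dimethylcarbamate | CCCCCC/C=C\CCCCCCCCCC(=C)C[C@H](OC(=O)N(C)C)C(=O)CS(=O)c1ccccc1 | intermediate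
13 | {(3S,15Z)-3-[(dimethylcarbamoyl)oxy]-5-methylidene-2-oxodocos-15-en-1-ylidene}(phenyl)sulfonium triflate | CCCCCC/C=C\CCCCCCCCCC(=C)C[C@H](OC(=O)N(C)C)C(=O)C=[S+]c1ccccc1.[O-]S(=O)(=O)C(F)(F)F | intermediate
14 | (1R,5S)-1-[(10Z)-heptadec-10-en-1-yl]-N,N-dimethyl-6-oxo-7-(phenylsulfanyl)-2,4-dioxabicyclo[3.3.1]nonan-3-iminium triflate | CCCCCC/C=C\CCCCCCCCC[C@]1(OC(=[N+](C)C)O2)CC(Sc3ccccc3)C(=O)[C@@H]2C1.[O-]S(=O)(=O)C(F)(F)F | intermediate
15 | (1R,5S)-1-[(10Z)-heptadec-10-en-1-yl]-7-(phenylsulfanyl)-2,4-dioxabicyclo[3.3.1]nonane-3,6-dione | CCCCCC/C=C\CCCCCCCCC[C@]1(OC(=O)O2)CC(Sc3ccccc3)C(=O)[C@@H]2C1 | intermediate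
16 | (1R,5S)-1-[(10Z)-heptadec-10-en-1-yl]-7-(phenylsulfinyl)-2,4-dioxabicyclo[3.3.1]nonane-3,6-dione | CCCCCC/C=C\CCCCCCCCC[C@]1(OC(=O)O2)CC(S(=O)c3ccccc3)C(=O)[C@@H]2C1 | intermediate
17 | (1R,5S)-1-[(10Z)-heptadec-10-en-1-yl]-2,4-dioxabicyclo[3.3.1]non-7-ene-3,6-dione | CCCCCC/C=C\CCCCCCCCC[C@]1(OC(=O)O2)C=CC(=O)[C@@H]2C1 | intermediate
18 | (4R,6S)-4-[(10Z)-heptadec-10-en-1-yl]-4,6-dihydroxycyclohex-2-en-1-one | CCCCCC/C=C\CCCCCCCCC[C@]1(O)C=CC(=O)[C@@H](O)C1 | target

**Total step count:** 8. **Longest linear sequence:** 8 steps (1 → 18).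

**Steps most likely to fail**

**Step 6 (key step).**
- What may go wrong: proton loss from the tertiary cation, or reversible capture of the thionium carbon by the carbamate oxygen, may outrun the double ring closure.
- The fallback uses known chemistry only. It closes the ring by olefin metathesis and forms the C4–O bond afterwards by halocyclisation on the ring. It sets out from 9.
- MeNH(OMe)·HCl with iPrMgCl converts the ester into the N-methoxy-N-methylamide F1.
- Allylmagnesium bromide at −78 °C gives the allyl ketone F2.
- The second-generation Grubbs catalyst in dilute CH2Cl2 joins the terminal allyl group to the 1,1-disubstituted alkene and gives the cyclohex-3-enone F3.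
- I2 in MeCN places iodonium on the ring face opposite to the carbamate. The carbamate carbonyl oxygen opens it at the tertiary carbon to give the iminium iodide F4.
- Buffered water hydrolyses F4 to the iodo carbonate F5. The same bicyclic constraint enforces the same cis relation.
- DBU removes HI from this β-iodo ketone (E1cB), and the sequence comes back to the route at 17.

**Step 8.**
- What may go wrong: hydroxide may enolise the liberated α-hydroxy ketone, with loss of configuration at C6, or start dehydration towards an aromatic ring.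
- The fallback is a detour through another oxidation level and sets out from 17.
- Luche reduction (NaBH4, CeCl3·7H2O, MeOH, −78 °C) gives the allylic alcohol F6. The configuration of its new carbinol does not matter.
- LiOH in THF–H2O then removes the carbonate from a compound that has no enolisable stereocentre and gives the triol F7.
- MnO2 in CH2Cl2 oxidises only the secondary allylic alcohol, and the sequence comes back to the route at 18.

**Step 3.**
- What may go wrong: sluggish magnesium insertion into the vinylic bromide, or attack of the alkenylmagnesium reagent on the ester instead of the epoxide.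
- The fallback inverts the polarity of the fragment union and sets out from 5.
- Kumada coupling with Me3SiCH2MgCl and Pd(PPh3)4 gives the allylsilane F8.
- F8 adds to methyl glyoxylate in an enantioselective Hosomi–Sakurai-type allylation catalysed by (S)-BINOL/TiCl2(OiPr)2 with 4 Å molecular sieves. The antipode of the ligand is available if the opposite sense is found.
- The sequence comes back to the route at 8.

**Further compounds**
F1 | step 6 | (2S,14Z)-1-[methoxy(methyl)amino]-4-methylidene-1-oxohenicos-14-en-2-yl dimethylcarbamate | CCCCCC/C=C\CCCCCCCCCC(=C)C[C@H](OC(=O)N(C)C)C(=O)N(C)OC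
F2 | step 6 | (5S,17Z)-7-methylidene-4-oxotetracosa-1,17-dien-5-yl dimethylcarbamate | CCCCCC/C=C\CCCCCCCCCC(=C)C[C@H](OC(=O)N(C)C)C(=O)CC=C
F3 | step 6 | (1S)-5-[(10Z)-heptadec-10-en-1-yl]-2-oxocyclohex-4-en-1-yl dimethylcarbamate | CCCCCC/C=C\CCCCCCCCCC1=CCC(=O)[C@@H](OC(=O)N(C)C)C1
F4 | step 6 | (1R,5S,8R)-1-[(10Z)-heptadec-10-en-1-yl]-8-iodo-N,N-dimethyl-6-oxo-2,4-dioxabicyclo[3.3.1]nonan-3-iminium iodide | CCCCCC/C=C\CCCCCCCCC[C@]1(OC(=[N+](C)C)O2)[C@H](I)CC(=O)[C@@H]2C1.[I-]
F5 | step 6 | (1R,5S,8R)-1-[(10Z)-heptadec-10-en-1-yl]-8-iodo-2,4-dioxabicyclo[3.3.1]nonane-3,6-dione | CCCCCC/C=C\CCCCCCCCC[C@]1(OC(=O)O2)[C@H](I)CC(=O)[C@@H]2C1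
F6 | step 8 | (1R,5S)-1-[(10Z)-heptadec-10-en-1-yl]-6-hydroxy-2,4-dioxabicyclo[3.3.1]non-7-en-3-one (C6 undefined) | CCCCCC/C=C\CCCCCCCCC[C@]1(OC(=O)O2)C=CC(O)[C@@H]2C1
F7 | step 8 | (1R,5S)-1-[(10Z)-heptadec-10-en-1-yl]cyclohex-2-ene-1,4,5-triol (C4 undefined) | CCCCCC/C=C\CCCCCCCCC[C@]1(O)C=CC(O)[C@@H](O)C1
F8 | step 3 | [(12Z)-2-methylidenenonadec-12-en-1-yl](trimethyl)silane | CCCCCC/C=C\CCCCCCCCCC(=C)C[Si](C)(C)C
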